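The route rests on cutting the aryl ether bond between the aminal oxygen and C8 of the naphthalene, so that the five-membered O-ring of the naphtho[1,8-bc]furan is closed last. The precursor is a racemising 3-hydroxy-3-(1-naphthyl)isoindolinone, assembled by Grignard addition to a phthalimide. In one operation a palladium-catalysed, hydroxyl-directed C–H etherification closes that ring and, by dynamic kinetic resolution with a chiral amino acid ligand, locks the labile hemiaminal carbon as the S spiro centre. The step exploits the peri relation between C8–H and the oxygen on the carbon attached to C1; the C2 oxygen substituent and the C4 methoxy group of the isoindolinone block every other C–H within reach.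

Key step: step 5

Remark: hemiaminal 8 is taken to equilibrate with its open-chain keto amide 9 (ring–chain tautomerism), so it is made and used as the racemate; which antipode of the ligand in step 5 gives the S product has to be established by experiment.

Step 1
Reactants: 1 3-methoxyphthalic anhydride; 2 2-(benzyloxy)ethan-1-amine
Product: 3 2-[2-(benzyloxy)ethyl]-4-methoxyisoindoline-1,3-dione
Conditions: toluene, Et3N (cat.), reflux, Dean–Stark
Reagents that add atoms: none
Why: Imide formation: the amine opens the anhydride to the amic acid, which closes to the imide on azeotropic removal of water, and the benzyl ether is inert.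

Step 2
Reactants: 4 6-methylnaphthalen-2-ol
Product: 5 1-bromo-6-methylnaphthalen-2-ol
Conditions: NBS (1.05 equiv), MeCN, 0 °C, dark
Reagents that add atoms: N-bromosuccinimide, O=C1CCC(=O)N1Br
Why: Electrophilic aromatic bromination of a 2-naphthol goes to C1, the most activated position next to OH, and the ionic conditions leave the benzylic methyl group untouched.

Step 3
Reactants: 5 1-bromo-6-methylnaphthalen-2-ol
Product: 6 2-(benzyloxy)-1-bromo-6-methylnaphthalene
Conditions: BnBr, K2CO3, DMF, rt
Reagents that add atoms: benzyl bromide, BrCc1ccccc1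
Why: Williamson ether synthesis on the naphthoxide; the benzyl ether withstands the Grignard step and the oxidative cyclisation and cannot migrate to carbon as a silyl group would.

Step 4
Reactants: 6 2-(benzyloxy)-1-bromo-6-methylnaphthalene (1.5 equiv); 3 2-[2-(benzyloxy)ethyl]-4-methoxyisoindoline-1,3-dione
Product: 8 rac-3-[2-(benzyloxy)-6-methylnaphthalen-1-yl]-2-[2-(benzyloxy)ethyl]-3-hydroxy-4-methoxyisoindolin-1-one, via arylmagnesium bromide 7 (not isolated)
Conditions: Mg turnings, I2 (cat.), THF, reflux; then 3, CH2Cl2, −20 °C to rt; aq NH4Cl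
Reagents that add atoms: none
Why: Aryl Grignard addition to an N-alkylphthalimide stops at the 3-hydroxy lactam, and chelation of magnesium between the methoxy oxygen and the neighbouring imide carbonyl should direct the aryl group to the carbonyl next to OMe, the new carbinol centre forming as a labile racemate.

Step 5
Reactants: 8 rac-3-[2-(benzyloxy)-6-methylnaphthalen-1-yl]-2-[2-(benzyloxy)ethyl]-3-hydroxy-4-methoxyisoindolin-1-one
Product: 10 (S)-3'-(benzyloxy)-2-[2-(benzyloxy)ethyl]-7-methoxy-7'-methylspiro[isoindoline-1,2'-naphtho[1,8-bc]furan]-3-one, via open-chain keto amide 9 (not isolated)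
Conditions: Pd(OAc)2 (10 mol %), Boc-tert-leucine (20 mol %, in the antipode that leads to (S)-10), PhI(OAc)2 (1.5 equiv), Li2CO3 (1.5 equiv), C6F6, 80 °C
Reagents that add atoms: none
Why: Proposed new method: the hemiaminal alkoxide of 8 binds divalent palladium, the amino acid ligand assists concerted metalation–deprotonation of the peri C8–H to a six-membered oxapalladacycle (Pd, O, spiro C, C1, C8a, C8), PhI(OAc)2 oxidises this to tetravalent palladium, and C8–O reductive elimination releases 10. The closest known reaction types are the hydroxyl-directed C–H activation/C–O cyclisation of tertiary alcohols with Pd(OAc)2 and PhI(OAc)2 and the amino acid ligand-controlled enantioselective C–H activation/C–O bond formation and kinetic resolutions; their merger into a dynamic kinetic resolution of a hemiaminal has not been shown. The one ring closed is the five-membered O-ring of the naphtho[1,8-bc]furan (O, spiro C, C1, C8a, C8), closed by reductive elimination from the palladacycle, formally a 5-exo attack of oxygen on C8. The spiro carbon is the only stereocentre: the enantiomers of 8 interconvert through the achiral keto amide 9 in the carbonate/acetate buffer, and the chiral ligand (catalyst control) should let only the alkoxide leading to the S product pass the C–H cleavage quickly. Site selectivity for C8–H is secured by geometry, since C2 of the naphthalene carries the benzyloxy group and C4 of the isoindolinone the methoxy group, so no other C–H lies within reach of the palladium alkoxide, and the tertiary carbinol has no hydrogen for β-hydride elimination. Once the O–C8 bond exists the aminal can no longer open, so the configuration is fixed.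

Step 6
Reactants: 10 (S)-3'-(benzyloxy)-2-[2-(benzyloxy)ethyl]-7-methoxy-7'-methylspiro[isoindoline-1,2'-naphtho[1,8-bc]furan]-3-one
Product: 11 (S)-3'-hydroxy-2-(2-hydroxyethyl)-7-methoxy-7'-methylspiro[isoindoline-1,2'-naphtho[1,8-bc]furan]-3-one
Conditions: H2 (1 atm), Pd/C, EtOAc/EtOH, rt
Reagents that add atoms: none
Why: Hydrogenolysis removes the aryl and the alkyl benzyl ether under neutral conditions that cannot ionise the N,O-ketal, and the quaternary, shielded spiro C–O bond should survive, so the S centre is untouched.

Compound list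
1 | 3-methoxyphthalic anhydride | COc1cccc2c1C(=O)OC2=O | starting material
2 | 2-(benzyloxy)ethan-1-amine | NCCOCc1ccccc1 | starting material
3 | 2-[2-(benzyloxy)ethyl]-4-methoxyisoindoline-1,3-dione | COc1cccc2c1C(=O)N(CCOCc1ccccc1)C2=O | intermediate
4 | 6-methylnaphthalen-2-ol | Cc1ccc2cc(O)ccc2c1 | starting material
5 | 1-bromo-6-methylnaphthalen-2-ol | Cc1ccc2c(Br)c(O)ccc2c1 | intermediate
6 | 2-(benzyloxy)-1-bromo-6-methylnaphthalene | Cc1ccc2c(Br)c(OCc3ccccc3)ccc2c1 | intermediate
7 | [2-(benzyloxy)-6-methylnaphthalen-1-yl]magnesium bromide | Cc1ccc2c([Mg]Br)c(OCc3ccccc3)ccc2c1 | intermediate (not isolated)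
8 | rac-3-[2-(benzyloxy)-6-methylnaphthalen-1-yl]-2-[2-(benzyloxy)ethyl]-3-hydroxy-4-methoxyisoindolin-1-one | COc1cccc2c1C(O)(c1c(OCc3ccccc3)ccc3cc(C)ccc13)N(CCOCc1ccccc1)C2=O | intermediate
9 | N-[2-(benzyloxy)ethyl]-2-[2-(benzyloxy)-6-methyl-1-naphthoyl]-3-methoxybenzamide | COc1cccc(C(=O)NCCOCc2ccccc2)c1C(=O)c1c(OCc2ccccc2)ccc2cc(C)ccc12 | intermediate (not isolated)
10 | (S)-3'-(benzyloxy)-2-[2-(benzyloxy)ethyl]-7-methoxy-7'-methylspiro[isoindoline-1,2'-naphtho[1,8-bc]furan]-3-one | COc1cccc2c1[C@]1(Oc3cc(C)cc4ccc(OCc5ccccc5)c1c34)N(CCOCc1ccccc1)C2=O | intermediate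
11 | (S)-3'-hydroxy-2-(2-hydroxyethyl)-7-methoxy-7'-methylspiro[isoindoline-1,2'-naphtho[1,8-bc]furan]-3-one | COc1cccc2c1[C@]1(Oc3cc(C)cc4ccc(O)c1c34)N(CCO)C2=O | target

Total step count: 6. Longest linear sequence: 5 steps (steps 2, 3, 4, 5 and 6, from 6-methylnaphthalen-2-ol).

Steps most likely to fail

Step 5. The ligand may discriminate poorly between the two hemiaminal alkoxides, or ring opening and reclosure of 8 may be slower than cyclisation, so that the product forms with low enantiomeric purity. The fallback sets out from 8 and comes back at 10. Without the chiral ligand, 8 is cyclised with Pd(OAc)2, PhI(OAc)2 and Li2CO3 in C6F6 at 100 °C, the known hydroxyl-directed C–H activation/C–O cyclisation of tertiary alcohols, which should give the racemic spiro dibenzyl ether F1. The enantiomers are then separated by preparative HPLC on an amylose tris(3,5-dimethylphenylcarbamate) phase, and the S enantiomer is 10 (to be assigned by electronic circular dichroism against calculation or by X-ray analysis).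

Step 4. The hindered aryl Grignard reagent may attack the imide carbonyl remote from the methoxy group, or add too slowly. The fallback sets out from 7 (and amine 2) and comes back at 8; it fixes the regiochemistry by directed ortho-metalation. Quenching 7 with DMF gives 2-(benzyloxy)-6-methyl-1-naphthaldehyde F2. Acylation of 2 with commercial 3-methoxybenzoyl chloride (Et3N, CH2Cl2) gives N-[2-(benzyloxy)ethyl]-3-methoxybenzamide F3. s-BuLi (2.2 equiv) and TMEDA in THF at −78 °C lithiate F3 at nitrogen and at C2, between the amide and the methoxy group, to the dilithio benzamide F4, which adds to F2 to give the hydroxy amide F5. Dess–Martin periodinane in CH2Cl2 oxidises F5 to keto amide 9, which closes to 8.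

Step 6. Hydrogenolysis may also cleave the benzylic spiro C–O bond, whose oxygen is an aryloxy leaving group. The fallback sets out from 8 and comes back at 11; it removes the benzyl groups before that bond exists. H2 and Pd/C in EtOAc should give the triol hemiaminal F6, and TBSCl with imidazole in DMF silylates the naphthol and the primary alcohol to the bis-silyl ether F7. The cyclisation of step 5, running through the silylated keto amide F8, gives the spiro bis-silyl ether F9, and TBAF buffered with AcOH in THF releases 11.

Further compounds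
F1 | step 5 | rac-3'-(benzyloxy)-2-[2-(benzyloxy)ethyl]-7-methoxy-7'-methylspiro[isoindoline-1,2'-naphtho[1,8-bc]furan]-3-one | COc1cccc2c1C1(Oc3cc(C)cc4ccc(OCc5ccccc5)c1c34)N(CCOCc1ccccc1)C2=O
F2 | step 4 | 2-(benzyloxy)-6-methyl-1-naphthaldehyde | Cc1ccc2c(C=O)c(OCc3ccccc3)ccc2c1
F3 | step 4 | N-[2-(benzyloxy)ethyl]-3-methoxybenzamide | COc1cccc(C(=O)NCCOCc2ccccc2)c1
F4 | step 4 | N,2-dilithio-N-[2-(benzyloxy)ethyl]-3-methoxybenzamide | COc1cccc(C(=O)N([Li])CCOCc2ccccc2)c1[Li]
F5 | step 4 | rac-N-[2-(benzyloxy)ethyl]-2-{[2-(benzyloxy)-6-methylnaphthalen-1-yl](hydroxy)methyl}-3-methoxybenzamide | COc1cccc(C(=O)NCCOCc2ccccc2)c1C(O)c1c(OCc2ccccc2)ccc2cc(C)ccc12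
F6 | step 6 | rac-3-hydroxy-3-(2-hydroxy-6-methylnaphthalen-1-yl)-2-(2-hydroxyethyl)-4-methoxyisoindolin-1-one | COc1cccc2c1C(O)(c1c(O)ccc3cc(C)ccc13)N(CCO)C2=O
F7 | step 6 | rac-3-{2-[(tert-butyldimethylsilyl)oxy]-6-methylnaphthalen-1-yl}-2-{2-[(tert-butyldimethylsilyl)oxy]ethyl}-3-hydroxy-4-methoxyisoindolin-1-one | COc1cccc2c1C(O)(c1c(O[Si](C)(C)C(C)(C)C)ccc3cc(C)ccc13)N(CCO[Si](C)(C)C(C)(C)C)C2=O
F8 | step 6 | N-{2-[(tert-butyldimethylsilyl)oxy]ethyl}-2-{2-[(tert-butyldimethylsilyl)oxy]-6-methyl-1-naphthoyl}-3-methoxybenzamide | COc1cccc(C(=O)NCCO[Si](C)(C)C(C)(C)C)c1C(=O)c1c(O[Si](C)(C)C(C)(C)C)ccc2cc(C)ccc12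
F9 | step 6 | 3'-[(tert-butyldimethylsilyl)oxy]-2-{2-[(tert-butyldimethylsilyl)oxy]ethyl}-7-methoxy-7'-methylspiro[isoindoline-1,2'-naphtho[1,8-bc]furan]-3-one, same spatial arrangement at the spiro carbon as 10 (descriptor R because the silyloxy group changes the priorities) | COc1cccc2c1[C@]1(Oc3cc(C)cc4ccc(O[Si](C)(C)C(C)(C)C)c1c34)N(CCO[Si](C)(C)C(C)(C)C)C2=O
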